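**Retrosynthetic overview**

- Numbering: ring B is C1 (CH bearing ring C), C2 (CH bearing CH2OH), C3 (C–CO2Me), C4 (=CH), C4a, C8a; ring A is C4a, C5–C8, C8a. The strategy rests on ring A, which carries H at C5, OMe at C6 and C8, and the free OH at C7 between them. This is the pattern left when a 3-methoxyfuran (C4a, C5, C6, C7 and the C7 oxygen) takes up a methoxyalkyne (C8a≡C8) and the oxygen bridge opens.
- Last C–C bonds: C4a–C8a and C7–C8, by intramolecular (4+2) cycloaddition of an acyclic furyl acrylate carrying a tethered ynol ether. Rings A and B form together in that step; ring C comes from syringaldehyde.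
- Before that: C3=C4 by aldol condensation with 4-methoxyfuran-2-carbaldehyde, C2–C3 by oxazolidinone-directed alkylation, and C1–C8a by conjugate addition of a methoxyacetylide to a sulfone-activated arylidene imide.
- Design constraints: the ynol ether never meets a carboxylic acid, the hydroxy ester from auxiliary removal is carried through its lactone, and the ring C phenol is freed before the primary alcohol.

Key step: step 13

Remark: the conjugate addition of step 5 is not relied on for facial control at C1. Compound 13 and its C1 epimer are diastereomers through the auxiliary; they are assumed to be separable by chromatography after step 6 and assignable by crystallography.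

**Route**

Step 1
Reactants: 1 syringaldehyde
Product: 2 4-(methoxymethoxy)-3,5-dimethoxybenzaldehyde
Conditions: MOMCl, i-Pr2NEt, CH2Cl2, 0 °C → rt
Reagents that add atoms: chloromethyl methyl ether, COCCl
Why: Base-mediated O-alkylation of the phenol gives a MOM ether that is inert to the Grignard, amide-base, hydride and thermal steps that follow.

Step 2
Reactants: 3 (phenylsulfonyl)acetic acid; 4 (S)-4-benzyloxazolidin-2-one
Product: 6 (S)-4-benzyl-3-[2-(phenylsulfonyl)acetyl]oxazolidin-2-one, via mixed pivalic anhydride 5 (not isolated)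
Conditions: PivCl, Et3N, THF, −20 °C; then 4, LiCl, −20 °C → rt
Reagents that add atoms: none
Why: N-Acylation of the oxazolidinone by a mixed pivalic anhydride under LiCl/Et3N activation needs no strong base, so the acidic sulfonyl-activated CH2 group is tolerated.

Step 3
Reactants: 2 4-(methoxymethoxy)-3,5-dimethoxybenzaldehyde; 6 (S)-4-benzyl-3-[2-(phenylsulfonyl)acetyl]oxazolidin-2-one
Product: 7 (S)-4-benzyl-3-[3-[4-(methoxymethoxy)-3,5-dimethoxyphenyl]-2-(phenylsulfonyl)prop-2-enoyl]oxazolidin-2-one (mixture of alkene isomers)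
Conditions: piperidine (cat.), AcOH (cat.), 4 Å MS, toluene, 80 °C
Reagents that add atoms: none
Why: Knoevenagel condensation of the doubly activated methylene group with the aryl aldehyde gives the arylidene, whose geometry is immaterial because its β-carbon becomes sp3 in step 5.

Step 4
Reactants: 8 2-chloro-1,1-dimethoxyethane
Product: 10 methoxyacetylene, via sodium methoxyacetylide 9 (not isolated)
Conditions: NaNH2 (3 equiv), liq. NH3, −33 °C; aq. NH4Cl, −40 °C; distil, keep cold
Reagents that add atoms: none
Why: Twofold elimination (methanol, then HCl) from the α-chloro acetal with NaNH2 is the classical dehydrohalogenation route to a 1-alkoxyalkyne, isolated by distillation of the low-boiling product.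

Step 5
Reactants: 7 arylidene sulfonyl imide; 10 methoxyacetylene
Product: 12 (S)-4-benzyl-3-[5-methoxy-3-[4-(methoxymethoxy)-3,5-dimethoxyphenyl]-2-(phenylsulfonyl)pent-4-ynoyl]oxazolidin-2-one (mixture of diastereomers at C2 and C3 of the acyl chain), via bromomagnesium methoxyacetylide 11 (not isolated)
Conditions: EtMgBr, THF, 0 °C; then 7, −40 → 0 °C; aq. NH4Cl, 0 °C
Reagents that add atoms: none
Why: Conjugate addition of an alkynyl Grignard reagent to an alkylidene activated by both sulfone and imide gives a stabilised enolate that does not react further; C1 (C3 of the acyl chain) is formed without reliable facial control and both epimers are carried on.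

Step 6
Reactants: 12 sulfonyl adduct
Product: 13 (S)-4-benzyl-3-[(3S)-5-methoxy-3-[4-(methoxymethoxy)-3,5-dimethoxyphenyl]pent-4-ynoyl]oxazolidin-2-one
Conditions: SmI2 (2.5 equiv), THF/MeOH, −78 °C; chromatography on Et3N-deactivated silica
Reagents that add atoms: none
Why: Reductive desulfonylation of the α-sulfonyl imide by electron transfer from SmI2 with methanol as proton source leaves the ynol ether and the auxiliary untouched, and chromatography should separate 13 from the (3R)-epimer formed beside it from the mixture 12, so that C1 is fixed here by separation of diastereomers.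

Step 7
Reactants: 13 (3S)-imide; 14 methyl bromoacetate
Product: 15 (S)-4-benzyl-3-[(2S,3S)-5-methoxy-2-(2-methoxy-2-oxoethyl)-3-[4-(methoxymethoxy)-3,5-dimethoxyphenyl]pent-4-ynoyl]oxazolidin-2-one
Conditions: NaN(SiMe3)2, THF, −78 °C; then 14, −78 → −40 °C
Reagents that add atoms: none
Why: Evans asymmetric alkylation, in which the chelated sodium (Z)-enolate is alkylated by the α-bromo ester on the face away from the benzyl group, sets C2 as (2S) under auxiliary control.

Step 8
Reactants: 15 alkylated imide
Product: 17 (4S)-4-[(1S)-3-methoxy-1-[4-(methoxymethoxy)-3,5-dimethoxyphenyl]prop-2-yn-1-yl]oxolan-2-one, via hydroxy ester 16 (not isolated)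
Conditions: LiBH4, THF, 0 °C → rt; aq. potassium sodium tartrate
Reagents that add atoms: none
Why: LiBH4 reduces the N-acyl oxazolidinone in preference to the methyl ester (reductive auxiliary removal), and the alkoxide so formed closes onto the ester by 5-exo-trig acyl substitution to the γ-lactone without touching a stereocentre.

Step 9
Reactants: 17 lactone
Product: 21 methyl (3S,4S)-3-[(tert-butyldimethylsilyloxy)methyl]-6-methoxy-4-[4-(methoxymethoxy)-3,5-dimethoxyphenyl]hex-5-ynoate, via potassium hydroxy carboxylate 18 (not isolated), via bis-silyl compound 19 (not isolated), via potassium silyloxy carboxylate 20 (not isolated)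
Conditions: KOH, MeOH/H2O, rt; evaporate; TBSCl, imidazole, DMF, rt; K2CO3, MeOH/H2O, 0 °C; evaporate; MeI, DMF, rt
Reagents that add atoms: potassium hydroxide, [K+].[OH-]; tert-butyldimethylsilyl chloride, CC(C)(C)[Si](C)(C)Cl; iodomethane, CI
Why: Saponification, silylation of both oxygens, mild hydrolysis of the labile silyl ester and SN2 methylation of the carboxylate convert the lactone (and any uncyclised 16) into the silyl ether ester without releasing a free hydroxy ester or a carboxylic acid next to the ynol ether.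

Step 10
Reactants: 22 4-bromofuran-2-carbaldehyde
Product: 23 4-bromo-2-(dimethoxymethyl)furan
Conditions: HC(OMe)3, p-TsOH (cat.), MeOH, rt
Reagents that add atoms: trimethyl orthoformate, COC(OC)OC; methanol, CO
Why: Acid-catalysed acetalisation with the orthoformate as water scavenger masks the aldehyde against methoxide in the next step.

Step 11
Reactants: 23 4-bromo-2-(dimethoxymethyl)furan
Product: 25 4-methoxyfuran-2-carbaldehyde, via methoxyfuran acetal 24 (not isolated)
Conditions: NaOMe, CuBr (10 mol %), MeOH/NMP, 100 °C; then aq. citric acid, THF, rt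
Reagents that add atoms: sodium methoxide, [Na+].[O-]C; water, O
Why: Ullmann-type copper-catalysed C–O coupling replaces the ring bromide by methoxide, and mild aqueous acid then hydrolyses the acetal, the formyl group tempering the acid sensitivity of the 3-alkoxyfuran.

Step 12
Reactants: 21 silyl ether ester; 25 4-methoxyfuran-2-carbaldehyde
Product: 27 methyl (E)-2-[(2R,3S)-1-(tert-butyldimethylsilyloxy)-5-methoxy-3-[4-(methoxymethoxy)-3,5-dimethoxyphenyl]pent-4-yn-2-yl]-3-(4-methoxyfuran-2-yl)prop-2-enoate, via acetoxy ester 26 (not isolated)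
Conditions: LiN(i-Pr)2, THF, −78 °C; 25; Ac2O, −78 → 0 °C; DBU, rt → 40 °C
Reagents that add atoms: none
Why: Aldol addition of the ester lithium enolate to the aldehyde, O-acetylation of the aldolate and E1cB elimination with DBU should give the thermodynamically preferred (E)-acrylate (furyl trans to the ester and cis to C2), the geometry the ring closure needs.

Step 13
Reactants: 27 furyl acrylate with tethered ynol ether
Product: 29 methyl (1S,2R)-2-[(tert-butyldimethylsilyloxy)methyl]-7-hydroxy-6,8-dimethoxy-1-[4-(methoxymethoxy)-3,5-dimethoxyphenyl]-1,2-dihydronaphthalene-3-carboxylate, via oxa-bridged cycloadduct 28 (not isolated)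
Conditions: o-C6H4Cl2 (0.01 M, degassed), BHT (10 mol %), 2,6-di-tert-butylpyridine (20 mol %), 170–190 °C, sealed tube, under argon
Reagents that add atoms: none
Why: Proposed new method: on heating, the furan (C4a, C5, C6, C7 as the diene) and the tethered methoxyalkyne (C8a≡C8) should combine in an asynchronous intramolecular (4+2) cycloaddition, in which the bond from the most nucleophilic furan carbon (C7, flanked by the ring oxygen and the methoxy-bearing C6) to the oxygen-bearing alkyne carbon C8 leads and the C4a–C8a bond follows, giving the 7-oxanorbornadiene 28. The closest known reaction type is the thermal intramolecular Diels–Alder reaction of furans with tethered alkynes (and of 2-amidofurans with tethered π-bonds) that ends in oxa-bridge opening to a phenol or aniline; an alkoxyalkyne as the 2π partner is the untested element. Ring B closes as the six-membered tether ring (C4a–C4=C3–C2–C1–C8a, the cis-disposed C3=C4 bond holding diene and alkyne within reach) and ring A as the new six-membered carbocycle, both through the same two bonds. The bridged adduct then ionises at C4a–O, because the cation is delocalised onto C6 and C8 where the two methoxy groups stabilise it, and loss of the C7 proton gives the C7 phenol irreversibly, which also pulls a reversible cycloaddition forward. The two bridgehead centres of 28 vanish on aromatisation and C1 and C2 are not touched, so no stereocentre is set here. The step needs only regiocontrol, which the four-atom tether (C4, C3, C2, C1) secures for the two C–C bonds and the methoxy-directed bridge opening secures for the position of the hydroxyl group.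

Step 14
Reactants: 29 cyclised silyl ether MOM ether
Product: 30 methyl (1S,2R)-2-[(tert-butyldimethylsilyloxy)methyl]-7-hydroxy-1-(4-hydroxy-3,5-dimethoxyphenyl)-6,8-dimethoxy-1,2-dihydronaphthalene-3-carboxylate
Conditions: ZnBr2, n-PrSH, CH2Cl2, 0 °C, 10 min
Reagents that add atoms: none
Why: ZnBr2-assisted acetal exchange transfers the methoxymethyl group to the thiol within minutes, freeing the ring C phenol while the silyl ether still blocks lactonisation of the hydroxymethyl group onto the ester.

Step 15
Reactants: 30 silyl ether bis-phenol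
Product: 31 methyl (1S,2R)-7-hydroxy-1-(4-hydroxy-3,5-dimethoxyphenyl)-2-(hydroxymethyl)-6,8-dimethoxy-1,2-dihydronaphthalene-3-carboxylate (CNP0143100.1)
Conditions: HF·pyridine, pyridine, THF, 0 °C → rt
Reagents that add atoms: none
Why: Fluoride-driven cleavage of the Si–O bond under buffered, nearly neutral conditions releases the primary alcohol without acid or base strong enough to close the lactone or move the C3=C4 double bond.

**Compound list**

1 | syringaldehyde | COc1cc(C=O)cc(OC)c1O | starting material
2 | 4-(methoxymethoxy)-3,5-dimethoxybenzaldehyde | COCOc1c(OC)cc(C=O)cc1OC | intermediate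
3 | (phenylsulfonyl)acetic acid | OC(=O)CS(=O)(=O)c1ccccc1 | starting material
4 | (S)-4-benzyloxazolidin-2-one | O=C1N[C@@H](Cc2ccccc2)CO1 | starting material
5 | (phenylsulfonyl)acetic pivalic anhydride (not isolated) | CC(C)(C)C(=O)OC(=O)CS(=O)(=O)c1ccccc1 | intermediate
6 | (S)-4-benzyl-3-[2-(phenylsulfonyl)acetyl]oxazolidin-2-one | O=C(CS(=O)(=O)c1ccccc1)N1[C@@H](Cc2ccccc2)COC1=O | intermediate
7 | (S)-4-benzyl-3-[3-[4-(methoxymethoxy)-3,5-dimethoxyphenyl]-2-(phenylsulfonyl)prop-2-enoyl]oxazolidin-2-one, alkene geometry not defined | COCOc1c(OC)cc(C=C(C(=O)N2[C@@H](Cc3ccccc3)COC2=O)S(=O)(=O)c2ccccc2)cc1OC | intermediate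
8 | 2-chloro-1,1-dimethoxyethane (chloroacetaldehyde dimethyl acetal) | COC(CCl)OC | starting material
9 | sodium methoxyacetylide (not isolated) | [Na+].[C-]#COC | intermediate
10 | methoxyacetylene | COC#C | intermediate
11 | bromomagnesium methoxyacetylide (not isolated) | COC#C[Mg]Br | intermediate
12 | (S)-4-benzyl-3-[5-methoxy-3-[4-(methoxymethoxy)-3,5-dimethoxyphenyl]-2-(phenylsulfonyl)pent-4-ynoyl]oxazolidin-2-one, mixture of diastereomers at C2 and C3 of the acyl chain | COC#CC(c1cc(OC)c(OCOC)c(OC)c1)C(C(=O)N1[C@@H](Cc2ccccc2)COC1=O)S(=O)(=O)c1ccccc1 | intermediate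
13 | (S)-4-benzyl-3-[(3S)-5-methoxy-3-[4-(methoxymethoxy)-3,5-dimethoxyphenyl]pent-4-ynoyl]oxazolidin-2-one | COC#C[C@H](c1cc(OC)c(OCOC)c(OC)c1)CC(=O)N1[C@@H](Cc2ccccc2)COC1=O | intermediate
14 | methyl bromoacetate | COC(=O)CBr | starting material
15 | (S)-4-benzyl-3-[(2S,3S)-5-methoxy-2-(2-methoxy-2-oxoethyl)-3-[4-(methoxymethoxy)-3,5-dimethoxyphenyl]pent-4-ynoyl]oxazolidin-2-one | COC#C[C@H](c1cc(OC)c(OCOC)c(OC)c1)[C@@H](C(=O)N1[C@@H](Cc2ccccc2)COC1=O)CC(=O)OC | intermediate
16 | methyl (3S,4S)-3-(hydroxymethyl)-6-methoxy-4-[4-(methoxymethoxy)-3,5-dimethoxyphenyl]hex-5-ynoate (not isolated) | COC#C[C@H](c1cc(OC)c(OCOC)c(OC)c1)[C@@H](CO)CC(=O)OC | intermediate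
17 | (4S)-4-[(1S)-3-methoxy-1-[4-(methoxymethoxy)-3,5-dimethoxyphenyl]prop-2-yn-1-yl]oxolan-2-one | COC#C[C@H](c1cc(OC)c(OCOC)c(OC)c1)[C@@H]1CC(=O)OC1 | intermediate
18 | potassium (3S,4S)-3-(hydroxymethyl)-6-methoxy-4-[4-(methoxymethoxy)-3,5-dimethoxyphenyl]hex-5-ynoate (not isolated) | COC#C[C@H](c1cc(OC)c(OCOC)c(OC)c1)[C@@H](CO)CC(=O)[O-].[K+] | intermediate
19 | tert-butyldimethylsilyl (3S,4S)-3-[(tert-butyldimethylsilyloxy)methyl]-6-methoxy-4-[4-(methoxymethoxy)-3,5-dimethoxyphenyl]hex-5-ynoate (not isolated) | COC#C[C@H](c1cc(OC)c(OCOC)c(OC)c1)[C@@H](CO[Si](C)(C)C(C)(C)C)CC(=O)O[Si](C)(C)C(C)(C)C | intermediate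
20 | potassium (3S,4S)-3-[(tert-butyldimethylsilyloxy)methyl]-6-methoxy-4-[4-(methoxymethoxy)-3,5-dimethoxyphenyl]hex-5-ynoate (not isolated) | COC#C[C@H](c1cc(OC)c(OCOC)c(OC)c1)[C@@H](CO[Si](C)(C)C(C)(C)C)CC(=O)[O-].[K+] | intermediate
21 | methyl (3S,4S)-3-[(tert-butyldimethylsilyloxy)methyl]-6-methoxy-4-[4-(methoxymethoxy)-3,5-dimethoxyphenyl]hex-5-ynoate | COC#C[C@H](c1cc(OC)c(OCOC)c(OC)c1)[C@@H](CO[Si](C)(C)C(C)(C)C)CC(=O)OC | intermediate
22 | 4-bromofuran-2-carbaldehyde | O=Cc1cc(Br)co1 | starting material
23 | 4-bromo-2-(dimethoxymethyl)furan | COC(OC)c1cc(Br)co1 | intermediate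
24 | 2-(dimethoxymethyl)-4-methoxyfuran (not isolated) | COC(OC)c1cc(OC)co1 | intermediate
25 | 4-methoxyfuran-2-carbaldehyde | O=Cc1cc(OC)co1 | intermediate
26 | methyl 3-acetoxy-2-[(2R,3S)-1-(tert-butyldimethylsilyloxy)-5-methoxy-3-[4-(methoxymethoxy)-3,5-dimethoxyphenyl]pent-4-yn-2-yl]-3-(4-methoxyfuran-2-yl)propanoate, mixture at the two new centres (not isolated) | COC#C[C@H](c1cc(OC)c(OCOC)c(OC)c1)[C@@H](CO[Si](C)(C)C(C)(C)C)C(C(=O)OC)C(OC(C)=O)c1cc(OC)co1 | intermediate
27 | methyl (E)-2-[(2R,3S)-1-(tert-butyldimethylsilyloxy)-5-methoxy-3-[4-(methoxymethoxy)-3,5-dimethoxyphenyl]pent-4-yn-2-yl]-3-(4-methoxyfuran-2-yl)prop-2-enoate | COC#C[C@H](c1cc(OC)c(OCOC)c(OC)c1)[C@@H](CO[Si](C)(C)C(C)(C)C)/C(C(=O)OC)=C\c1cc(OC)co1 | intermediate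
28 | oxa-bridged cycloadduct (7-oxanorbornadiene with O joining C4a and C7; bridgehead configuration not defined; not isolated) | COC(=O)C1=CC23OC(C(OC)=C2)C(OC)=C3[C@H](c2cc(OC)c(OCOC)c(OC)c2)[C@H]1CO[Si](C)(C)C(C)(C)C | intermediate
29 | methyl (1S,2R)-2-[(tert-butyldimethylsilyloxy)methyl]-7-hydroxy-6,8-dimethoxy-1-[4-(methoxymethoxy)-3,5-dimethoxyphenyl]-1,2-dihydronaphthalene-3-carboxylate | COC(=O)C1=Cc2cc(OC)c(O)c(OC)c2[C@H](c2cc(OC)c(OCOC)c(OC)c2)[C@H]1CO[Si](C)(C)C(C)(C)C | intermediate
30 | methyl (1S,2R)-2-[(tert-butyldimethylsilyloxy)methyl]-7-hydroxy-1-(4-hydroxy-3,5-dimethoxyphenyl)-6,8-dimethoxy-1,2-dihydronaphthalene-3-carboxylate | COC(=O)C1=Cc2cc(OC)c(O)c(OC)c2[C@H](c2cc(OC)c(O)c(OC)c2)[C@H]1CO[Si](C)(C)C(C)(C)C | intermediate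
31 | methyl (1S,2R)-7-hydroxy-1-(4-hydroxy-3,5-dimethoxyphenyl)-2-(hydroxymethyl)-6,8-dimethoxy-1,2-dihydronaphthalene-3-carboxylate (CNP0143100.1) | COC(=O)C1=Cc2cc(OC)c(O)c(OC)c2[C@H](c2cc(OC)c(O)c(OC)c2)[C@H]1CO | target

**Step count and risks**

Total step count: 15. Longest linear sequence: 11 steps (steps 1, 3, 5, 6, 7, 8, 9, 12, 13, 14, 15, from syringaldehyde).

Steps most likely to fail:

Step 13. The cycloaddition may be too slow at a temperature the ynol ether and the furyl acrylate survive, so that polymerisation, alkene isomerisation or reversal of the bridged adduct wins before the bridge opens. The fallback uses known chemistry, sets out from syringaldehyde 1 and comes back at the target 31. Wittig olefination of 1 with Ph3P=CHCO2Me should give methyl sinapate F1. Oxidation of F1 with FeCl3 in aqueous acetone should couple two molecules at their β-carbons, and the bis(quinone methide) should close to racemic dimethyl trans-7-hydroxy-1-(4-hydroxy-3,5-dimethoxyphenyl)-6,8-dimethoxy-1,2-dihydronaphthalene-2,3-dicarboxylate F2. LiBH4 should reduce the non-conjugated C2 ester of F2 in preference to the conjugated C3 ester and give racemic 31. Preparative chromatography on a chiral stationary phase would then remove the enantiomer of the target F3 and deliver 31.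

Step 5. The acetylide may attack the imide carbonyl groups and strip the auxiliary, or add too slowly to the electron-rich arylidene; the addition also has no facial control, so a substantial part of the material is expected to be lost as the C1 epimer. The fallback sets out from aldehyde 2 and comes back at 13, with the addition run on an ester before the auxiliary is attached. Knoevenagel condensation of 2 with commercial methyl (phenylsulfonyl)acetate should give methyl 3-[4-(methoxymethoxy)-3,5-dimethoxyphenyl]-2-(phenylsulfonyl)prop-2-enoate F4. Addition of the Grignard reagent 11 should give the sulfonyl ester adduct F5, and SmI2 should remove the sulfone to give racemic methyl 5-methoxy-3-[4-(methoxymethoxy)-3,5-dimethoxyphenyl]pent-4-ynoate F6. LiOH should give the lithium carboxylate F7, which is never acidified. PivCl should convert F7 into the mixed pivalic anhydride F8, and 4 with Et3N and LiCl should give 13 together with (S)-4-benzyl-3-[(3R)-5-methoxy-3-[4-(methoxymethoxy)-3,5-dimethoxyphenyl]pent-4-ynoyl]oxazolidin-2-one F9, which is removed by chromatography as in step 6.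

Step 12. The elimination may erode the alkene geometry, or the aldolate may revert before it is acetylated. The fallback sets out from ester 21 and comes back at 27, replacing the aldol condensation by an olefination. LiN(i-Pr)2 followed by ClP(O)(OEt)2 should give the ketene acetal phosphate F10. Excess LiN(i-Pr)2 should induce the 1,3-shift of phosphorus from oxygen to carbon and give the α-phosphono ester F11. Horner–Wadsworth–Emmons reaction of F11 with aldehyde 25 (NaH, THF) should then give 27.

**Further compounds**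

F1 | step 13 | methyl sinapate | COC(=O)/C=C/c1cc(OC)c(O)c(OC)c1
F2 | step 13 | dimethyl trans-7-hydroxy-1-(4-hydroxy-3,5-dimethoxyphenyl)-6,8-dimethoxy-1,2-dihydronaphthalene-2,3-dicarboxylate, racemic, one enantiomer drawn | COC(=O)C1=Cc2cc(OC)c(O)c(OC)c2[C@H](c2cc(OC)c(O)c(OC)c2)[C@H]1C(=O)OC
F3 | step 13 | enantiomer of the target, methyl (1R,2S)-7-hydroxy-1-(4-hydroxy-3,5-dimethoxyphenyl)-2-(hydroxymethyl)-6,8-dimethoxy-1,2-dihydronaphthalene-3-carboxylate | COC(=O)C1=Cc2cc(OC)c(O)c(OC)c2[C@@H](c2cc(OC)c(O)c(OC)c2)[C@@H]1CO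
F4 | step 5 | methyl 3-[4-(methoxymethoxy)-3,5-dimethoxyphenyl]-2-(phenylsulfonyl)prop-2-enoate, alkene geometry not defined | COCOc1c(OC)cc(C=C(C(=O)OC)S(=O)(=O)c2ccccc2)cc1OC
F5 | step 5 | methyl 5-methoxy-3-[4-(methoxymethoxy)-3,5-dimethoxyphenyl]-2-(phenylsulfonyl)pent-4-ynoate, mixture of diastereomers | COC#CC(c1cc(OC)c(OCOC)c(OC)c1)C(C(=O)OC)S(=O)(=O)c1ccccc1
F6 | step 5 | methyl 5-methoxy-3-[4-(methoxymethoxy)-3,5-dimethoxyphenyl]pent-4-ynoate, racemic | COC#CC(c1cc(OC)c(OCOC)c(OC)c1)CC(=O)OC
F7 | step 5 | lithium 5-methoxy-3-[4-(methoxymethoxy)-3,5-dimethoxyphenyl]pent-4-ynoate, racemic | COC#CC(c1cc(OC)c(OCOC)c(OC)c1)CC(=O)[O-].[Li+]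
F8 | step 5 | 5-methoxy-3-[4-(methoxymethoxy)-3,5-dimethoxyphenyl]pent-4-ynoic pivalic anhydride, racemic | COC#CC(c1cc(OC)c(OCOC)c(OC)c1)CC(=O)OC(=O)C(C)(C)C
F9 | step 5 | (S)-4-benzyl-3-[(3R)-5-methoxy-3-[4-(methoxymethoxy)-3,5-dimethoxyphenyl]pent-4-ynoyl]oxazolidin-2-one, C3 epimer of 13 | COC#C[C@@H](c1cc(OC)c(OCOC)c(OC)c1)CC(=O)N1[C@@H](Cc2ccccc2)COC1=O
F10 | step 12 | ketene acetal phosphate of 21, diethyl [(3R,4S)-3-[(tert-butyldimethylsilyloxy)methyl]-1,6-dimethoxy-4-[4-(methoxymethoxy)-3,5-dimethoxyphenyl]hex-1-en-5-yn-1-yl] phosphate, enol geometry not defined | COC#C[C@H](c1cc(OC)c(OCOC)c(OC)c1)[C@@H](CO[Si](C)(C)C(C)(C)C)C=C(OC)OP(=O)(OCC)OCC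
F11 | step 12 | methyl (3S,4S)-3-[(tert-butyldimethylsilyloxy)methyl]-2-(diethoxyphosphoryl)-6-methoxy-4-[4-(methoxymethoxy)-3,5-dimethoxyphenyl]hex-5-ynoate, mixture at C2 | COC#C[C@H](c1cc(OC)c(OCOC)c(OC)c1)[C@@H](CO[Si](C)(C)C(C)(C)C)C(C(=O)OC)P(=O)(OCC)OCC
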